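The route rests on cutting the side chain at C1′–C2′ and C4′–C5′. The feature used is that the lactone-ring carbinol C3 and the side-chain carbinol C6′ are joined by five methylenes (C1′–C5′): each carbinol with its adjacent CH2 can come from an enantiopure terminal epoxide, and C2′–C4′ from propyne. In one pot, 1,3-dilithiopropyne opens (S)-1,2-epoxyheptane through its propargylic carbon, and the acetylide that remains, once BF3·OEt2 is added, opens an (S)-(2-bromoaryl)methyl oxirane, which gives the whole carbon chain with both stereocentres in place. The aryl epoxide carries benzyl ethers on the two phenols and a bromine at the carbon that later bears the lactone carbonyl C1.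

Key step: step 4

Remarks on the chemistry (assumptions and design choices):
- Atom labels: the isochromanone is numbered C1 (carbonyl), O2, C3, C4, C4a–C8a; the side chain is C1′–C11′ counted outward from C3.
- Assumption: 1,3-bis(benzyloxy)-5-bromobenzene is taken as a catalogue compound; it is otherwise one benzylation away from 5-bromoresorcinol.
- Benzyl ethers replace methyl ethers on the phenols, so the final unmasking is a neutral hydrogenolysis and no boron trihalide meets the free secondary alcohol and the lactone.
- The triple bond is saturated before the palladium step, because an aryl-palladium intermediate could add across the tethered alkyne (a six-membered exo closure is available) in competition with CO insertion.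

Step 1
Reactants: 1 1,3-bis(benzyloxy)-5-bromobenzene; 2 (S)-epichlorohydrin
Product: 4 (S)-1-[3,5-bis(benzyloxy)phenyl]-3-chloropropan-2-ol, via 3,5-bis(benzyloxy)phenylmagnesium bromide 3 (not isolated)
Conditions: Mg, THF, 40 °C; then CuI (10 mol %), 2 (1.2 equiv), THF, −40 → 0 °C; aq HCl (1 M)
Reagents that add atoms: none
Why: Copper-catalysed Grignard opening of an epoxide, in which the aryl group attacks the unsubstituted ring carbon by SN2 faster than it displaces chloride at low temperature, so the carbinol carbon is not touched and keeps its configuration (descriptor stays S).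

Step 2
Reactants: 4 (S)-1-[3,5-bis(benzyloxy)phenyl]-3-chloropropan-2-ol
Product: 5 (S)-1-[3,5-bis(benzyloxy)-2-bromophenyl]-3-chloropropan-2-ol
Conditions: NBS (1.0 equiv), MeCN, 0 °C, dark
Reagents that add atoms: N-bromosuccinimide, O=C1CCC(=O)N1Br
Why: Electrophilic aromatic bromination of a doubly alkoxy-activated ring should go to the position ortho to the alkyl chain and para to one benzyloxy group, because the site between the two ethers is more hindered, while the polar solvent and darkness keep radical bromination of the benzylic CH2 groups out and the epoxide is not yet present to be opened by traces of HBr.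

Step 3
Reactants: 5 (S)-1-[3,5-bis(benzyloxy)-2-bromophenyl]-3-chloropropan-2-ol
Product: 6 (S)-2-[3,5-bis(benzyloxy)-2-bromobenzyl]oxirane
Conditions: NaOH (2 equiv), MeOH–THF, 0 °C → rt
Reagents that add atoms: none
Why: Intramolecular Williamson etherification (3-exo-tet closure) in which the alkoxide displaces the primary chloride, so the C–O bond at the stereocentre is never broken and the configuration is retained (descriptor stays S).

Step 4
Reactants: 7 propyne; 8 (S)-1,2-epoxyheptane; 6 (S)-2-[3,5-bis(benzyloxy)-2-bromobenzyl]oxirane
Product: 11 (2R,8S)-1-[3,5-bis(benzyloxy)-2-bromophenyl]tridec-4-yne-2,8-diol, via 1,3-dilithiopropyne 9 (not isolated), via lithium (S)-1-lithiodec-1-yn-5-olate 10 (not isolated)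
Conditions: 7 (1.05 equiv), n-BuLi (2.0 equiv), Et2O–hexane, −78 °C → rt; 8 (1.0 equiv), THF, 0 °C → rt; −78 °C, BF3·OEt2 (3 equiv), then 6 (0.8 equiv), THF; aq NH4Cl
Reagents that add atoms: none
Why: Twofold deprotonation of propyne gives dianion 9, whose sp3 propargylic carbanion is far more basic and nucleophilic than its acetylide end, so it alone attacks the unsubstituted ring carbon of 8 by SN2 (bond C4′–C5′) and leaves the lithium acetylide–alkoxide 10. A lithium acetylide does not open an epoxide at −78 °C unaided, so the second bond (C1′–C2′) forms only when BF3·OEt2 activates epoxide 6 and the acetylide attacks its terminal CH2, again by SN2. The closest known reaction types are the propargylation of electrophiles by 1,3-dilithiopropyne and the BF3-promoted alkynylation of terminal epoxides (Yamaguchi–Hirao reaction). No ring is closed and no stereocentre is created: only primary carbons are attacked, so C6′ and C3 keep the configuration of the two enantiopure epoxides (the descriptor at the aryl-side carbinol changes from S to R only because the CIP priorities change). The step needs the two carbanion sites to react in order, terminal regioselectivity and tolerance of the C–Br bond; the first follows from the basicity gap between the two sites, the second from the steric bias of monosubstituted oxiranes, and the third from using exactly two equivalents of n-BuLi per propyne and one equivalent of 8 per dianion, so that no alkyl- or propargyllithium able to exchange with bromine is left when 6 is added. The surplus BF3·OEt2 makes up for the equivalent bound by the alkoxide of 10.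

Step 5
Reactants: 11 (2R,8S)-1-[3,5-bis(benzyloxy)-2-bromophenyl]tridec-4-yne-2,8-diol
Product: 12 (2R,8S)-1-[3,5-bis(benzyloxy)-2-bromophenyl]tridecane-2,8-diol
Conditions: H2 (3 atm), RhCl(PPh3)3 (5 mol %), toluene–EtOH (1:1), 40 °C
Reagents that add atoms: none
Why: Homogeneous catalytic hydrogenation with the monovalent rhodium complex should saturate the internal alkyne through the cis-alkene while leaving the aryl C–Br bond and the benzyl ethers intact, since this catalyst does not effect hydrogenolysis under these conditions.

Step 6
Reactants: 12 (2R,8S)-1-[3,5-bis(benzyloxy)-2-bromophenyl]tridecane-2,8-diol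
Product: 13 (R)-6,8-bis(benzyloxy)-3-[(S)-6-hydroxyundecyl]isochroman-1-one
Conditions: CO (1 atm), Pd(OAc)2 (5 mol %), Xantphos (6 mol %), Et3N (3 equiv), toluene, 90 °C
Reagents that add atoms: carbon monoxide, [C-]#[O+]
Why: Palladium-catalysed intramolecular alkoxycarbonylation (carbonylative lactonisation), in which zerovalent palladium inserts into the C–Br bond, CO inserts, and the C2 hydroxyl captures the acyl-palladium to close the six-membered lactone, whereas the remote hydroxyl could only form a twelve-membered ring; the C–O bond at C3 is not broken, so the R configuration is kept.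

Step 7
Reactants: 13 (R)-6,8-bis(benzyloxy)-3-[(S)-6-hydroxyundecyl]isochroman-1-one
Product: 14 (R)-6,8-dihydroxy-3-[(S)-6-hydroxyundecyl]isochroman-1-one (target)
Conditions: H2 (1 atm), 10% Pd/C, EtOAc–MeOH, rt
Reagents that add atoms: none
Why: Hydrogenolysis of the two aryl benzyl ethers over palladium on carbon should free both phenols under neutral conditions, while the lactone C3–O bond (not benzylic), the secondary alcohol and both stereocentres are unaffected.

Compound list
1 | 1,3-bis(benzyloxy)-5-bromobenzene | Brc1cc(OCc2ccccc2)cc(OCc2ccccc2)c1 | starting material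
2 | (S)-epichlorohydrin, (S)-2-(chloromethyl)oxirane | ClC[C@@H]1CO1 | starting material
3 | 3,5-bis(benzyloxy)phenylmagnesium bromide | Br[Mg]c1cc(OCc2ccccc2)cc(OCc2ccccc2)c1 | intermediate (not isolated)
4 | (S)-1-[3,5-bis(benzyloxy)phenyl]-3-chloropropan-2-ol | ClC[C@@H](O)Cc1cc(OCc2ccccc2)cc(OCc2ccccc2)c1 | intermediate
5 | (S)-1-[3,5-bis(benzyloxy)-2-bromophenyl]-3-chloropropan-2-ol | ClC[C@@H](O)Cc1cc(OCc2ccccc2)cc(OCc2ccccc2)c1Br | intermediate
6 | (S)-2-[3,5-bis(benzyloxy)-2-bromobenzyl]oxirane | Brc1c(OCc2ccccc2)cc(OCc2ccccc2)cc1C[C@H]1CO1 | intermediate
7 | propyne | CC#C | starting material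
8 | (S)-1,2-epoxyheptane, (S)-2-pentyloxirane | CCCCC[C@H]1CO1 | starting material
9 | 1,3-dilithiopropyne | [Li]CC#C[Li] | intermediate (not isolated)
10 | lithium (S)-1-lithiodec-1-yn-5-olate | CCCCC[C@H](O[Li])CCC#C[Li] | intermediate (not isolated)
11 | (2R,8S)-1-[3,5-bis(benzyloxy)-2-bromophenyl]tridec-4-yne-2,8-diol | CCCCC[C@H](O)CCC#CC[C@@H](O)Cc1cc(OCc2ccccc2)cc(OCc2ccccc2)c1Br | intermediate
12 | (2R,8S)-1-[3,5-bis(benzyloxy)-2-bromophenyl]tridecane-2,8-diol | CCCCC[C@H](O)CCCCC[C@@H](O)Cc1cc(OCc2ccccc2)cc(OCc2ccccc2)c1Br | intermediate
13 | (R)-6,8-bis(benzyloxy)-3-[(S)-6-hydroxyundecyl]isochroman-1-one | CCCCC[C@H](O)CCCCC[C@@H]1Cc2cc(OCc3ccccc3)cc(OCc3ccccc3)c2C(=O)O1 | intermediate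
14 | (R)-6,8-dihydroxy-3-[(S)-6-hydroxyundecyl]isochroman-1-one | CCCCC[C@H](O)CCCCC[C@@H]1Cc2cc(O)cc(O)c2C(=O)O1 | target

Total step count: 7. Longest linear sequence: 7 steps (1 → 4 → 5 → 6 → 11 → 12 → 13 → 14); propyne 7 and epoxide 8 are bought and enter at step 4.

Steps most likely to fail, with fallbacks

Step 4. The Lewis acid may be tied up by the lithium alkoxide and the mixed aggregates, so that the second epoxide opening stalls. Allenyl-type attack may intrude in the first opening. Unconsumed carbanion may undergo bromine–lithium exchange with 6. An amine additive such as TMEDA, should it be needed to form the dianion, would also bind BF3 and call for a further equivalent. The fallback separates the two bond formations and masks the first hydroxyl. It sets out from 8: opening with a slight excess of dianion 9 and aqueous quench should give (S)-dec-1-yn-5-ol F1. Silylation (TBSCl, imidazole, DMF) should give (S)-tert-butyl(dec-1-yn-5-yloxy)dimethylsilane F2. Its lithium acetylide (n-BuLi, 1.0 equiv, THF, −78 °C), which now has no competing alkoxide, is combined with BF3·OEt2 and 6 and should give (2R,8S)-1-[3,5-bis(benzyloxy)-2-bromophenyl]-8-[(tert-butyldimethylsilyl)oxy]tridec-4-yn-2-ol F3. Desilylation with Bu4NF in THF brings the sequence back to the route at 11.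

Step 6. Oxidative addition into the hindered, electron-rich C–Br bond may be slow. Hydrodebromination may then take over, through alcohol oxidation at palladium. The aryl-palladium may also arylate the ring of the neighbouring benzyl ether before CO inserts. The fallback avoids palladium and sets out from 12. n-BuLi (3.3 equiv, THF, −78 °C) should deprotonate both hydroxyls and exchange the bromine for lithium. Quenching the aryllithium with CO2 and acidifying should give 2,4-bis(benzyloxy)-6-[(2R,8S)-2,8-dihydroxytridecyl]benzoic acid F4. With catalytic TsOH in toluene this should close to the six-membered lactone and return to the route at 13.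

Step 5. Hydrogen uptake may stall at the cis-alkene, or turnover with the rhodium complex may be too slow on the internal alkyne. The fallback changes the order of events and sets out from 11. Carbonylative lactonisation with the alkyne still present uses the catalyst of step 6 under raised CO pressure (about 10 atm), so that CO insertion outruns addition of aryl-palladium across the triple bond. It should give (R)-6,8-bis(benzyloxy)-3-[(S)-6-hydroxyundec-2-yn-1-yl]isochroman-1-one F5. One hydrogenation over Pd/C (H2, EtOAc–MeOH) then saturates the alkyne and removes both benzyl groups, returning to the route at target 14.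

Further compounds
F1 | step 4 | (S)-dec-1-yn-5-ol | CCCCC[C@H](O)CCC#C
F2 | step 4 | (S)-tert-butyl(dec-1-yn-5-yloxy)dimethylsilane | CCCCC[C@H](O[Si](C)(C)C(C)(C)C)CCC#C
F3 | step 4 | (2R,8S)-1-[3,5-bis(benzyloxy)-2-bromophenyl]-8-[(tert-butyldimethylsilyl)oxy]tridec-4-yn-2-ol | CCCCC[C@H](O[Si](C)(C)C(C)(C)C)CCC#CC[C@@H](O)Cc1cc(OCc2ccccc2)cc(OCc2ccccc2)c1Br
F4 | step 6 | 2,4-bis(benzyloxy)-6-[(2R,8S)-2,8-dihydroxytridecyl]benzoic acid | CCCCC[C@H](O)CCCCC[C@@H](O)Cc1cc(OCc2ccccc2)cc(OCc2ccccc2)c1C(O)=O
F5 | step 5 | (R)-6,8-bis(benzyloxy)-3-[(S)-6-hydroxyundec-2-yn-1-yl]isochroman-1-one | CCCCC[C@H](O)CCC#CC[C@@H]1Cc2cc(OCc3ccccc3)cc(OCc3ccccc3)c2C(=O)O1
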